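The target that stays once the peak has passed is a leftover, and the size of that leftover is what you follow here, in Friday's flask.

all flasks: temperature 110 °C

| run | substrate | partner | remark | time |
|---|---|---|---|---|
| Friday's | 0.039 M | 1 equiv | the very flask that is asked about, followed so far |  |
| Saturday's | 0.019 M | 1 equiv | run made earlier |  |
| flask | 0.039 M | 1.00 equiv |  | 8.0 d |

| run | time / d | target / % |
|---|---|---|
| Friday's | 0.333 | 14.9 |
| Friday's | 0.833 | 29.5 |
| Friday's | 1.67 | 21.6 |
| Friday's | 2.50 | 14.8 |
| Friday's | 4.00 | 12.1 |
| Friday's | 5.00 | 9.8 |
| Saturday's | 0.833 | 23.6 |
| Saturday's | 1.25 | 23.9 |
| Saturday's | 2.00 | 17.7 |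
| Saturday's | 4.00 | 11.6 |
| Saturday's | 6.00 | 11.0 |
| Saturday's | 10.0 | 9.8 |

(each reading ± 0.5 percentage points)

- removed target is counted in
- the analysis behind the earlier runs scatters by 0.5 percentage points, standard deviation
- on the list of suspects stand: target <-> isomer of the product; 2 second intermediate -> homo product; partner -> second intermediate; open intermediate + second intermediate <-> target; substrate -> open intermediate
- the earlier runs do not show what temperature does; that part of a forecast is a guess
- additions bring no volume worth counting

- eta: at 8.0 d add partner, 100% of the amount charged, then wait 15 d
- beta: at 8.0 d take out 90% of the target then present, then wait 15 d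
- theta: at 8.0 d raise the temperature by 20 K, then wait 15 d
- zeta: change nothing and wait 15 d more

1. target, in percent of the substrate first charged, at 8.0 d
2. the remedy with the largest gain of target, or "none" below 2 percentage points (eta / beta / theta / zeta / none)
3. target present, with what was taken out counted in, in percent of the substrate first charged, after eta
4. target present, with what was taken out counted in, in percent of the substrate first charged, after zeta

1. Who does what. On the list of suspects, substrate opens to open intermediate, and partner turns into second intermediate. These two join to give target, which turns into its isomer. Second intermediate can also pair with itself to give homo product. Each target uses one second intermediate, so target plus isomer cannot exceed the partner charged.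

2. The leftover. Friday's run peaks near 29.5%, then reads 9.8% at 5.00 d. Saturday's run, at half the concentration, reads 9.8% at 10.0 d. I read the peak as kinetic control and the leftover as thermodynamic control.

3. The quantity. Call s the late share, the late target divided by the partner charged, both in percent of the substrate: s = 0.0980.

4. The zero of the scale. If the whole partner charge ended as target and isomer, and the two were equally stable, s would be 0.5. The reading is 5.10 times lower, so part of the partner stands outside target and isomer, as homo product or second intermediate, or the balance leans to the isomer, or both. These readings cannot divide the two.

5. My reckoning. At 8.0 d I put the target at s times the charge, 9.80%, and I expect zeta to leave it there. Beta takes out 8.82%, and I let what remains of the charge settle back to the share s of itself, so I reckon the gain at 8 percentage points. Eta doubles the partner charge, which I reckon gives 9.8 points if enough open intermediate remains, and the runs read target, not open intermediate. Theta is a guess: if the lean comes from heat released on isomerising, warming raises s, and the gap up to 0.5 is wider than s itself. So I name theta.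

6. The forecast gives 9.2% (range 8% to 10.2%), 6.8% after zeta and 13.5% after eta, and it names eta, saying “Fresh partner should raise the pool”, so it differs from my reckoning on zeta, on eta and on the choice.

7. The flask gives 9.76%, then 9.70% after zeta and 11.9% after eta. The gains are 16 points for theta, 7.7 points for beta and 2.2 points for eta, so the best remedy is theta. My eta figure stood well above its gain.

    target ⇌ isomer of the product (K = 7.10, k = 0.0605 h⁻¹, Ea = 118 kJ mol⁻¹, ΔH = −88.0 kJ mol⁻¹)
    2 second intermediate → homo product (k = 0.335 M⁻¹ h⁻¹, Ea = 76.0 kJ mol⁻¹)
    partner → second intermediate (k = 0.402 h⁻¹, Ea = 125 kJ mol⁻¹)
    open intermediate + second intermediate ⇌ target (K = 959 M⁻¹, k = 3.68 M⁻¹ h⁻¹, Ea = 68.0 kJ mol⁻¹, ΔH = −26.0 kJ mol⁻¹)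
    substrate → open intermediate (k = 0.0947 h⁻¹, Ea = 123 kJ mol⁻¹)
    (constants at 110 °C)

Now take the neighbouring flask, like the asked flask but charged with 0.250 equiv of partner and read at 8.00 d. The late share gives 2.45% target, and that flask holds 2.94%, beside 20.9% isomer, so its own share is 0.118. The asked flask held 21.3% open intermediate at the moment of eta, while the neighbouring flask ends with 76.2%.

(All runs are calculated on assumed constants; scatter was added.)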